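**Retrosynthetic overview**

1. The target is a trans-1-aryl-1,2-dihydronaphthalene (ring A = the dimethoxybenzo ring, ring B = C1–C4/C4a/C8a). Enabling feature: C1 carries two identical 3,4-dimethoxyphenyl units, one as ring A (bound through C8a) and one as the pendant aryl. In an open-chain precursor C1 is therefore not a stereocentre, and C4a lies para to the C7 methoxy group, the nucleophilic position of a veratryl ring.
2. Key disconnection C4–C4a: acid-triggered Friedel–Crafts cyclodehydration of the acyclic enol ether 8 (C4 at the aldehyde oxidation level). One operation closes ring B, selects one of two diastereotopic veratryl rings (creating C1 trans to the C2 methyl), and installs the C3=C4 alkene.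
3. Enol ether 8 comes from methyl ketone 7 by Wittig methoxymethylenation (brings in C4); 7 comes from alcohol 6 by oxidation.
4. C1–C2 disconnection: SN2 opening of (2S,3S)-2,3-dimethyloxirane 4 by the lithium anion of bis(3,4-dimethoxyphenyl)methane 3 sets the only pre-formed stereocentre (C2). Compound 3 comes from veratryl alcohol 1 and veratrole 2.
5. Ring order: both arenes are bought; ring B is the only ring formed, in the last step.

Key step: step 5

Assumption: (2S,3S)-2,3-dimethyloxirane (4) is taken as a purchasable single enantiomer; it is otherwise available from (2S,3S)-butane-2,3-diol by the standard diol-to-epoxide sequence with net retention.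

Step 1
Reactants: 1 (3,4-dimethoxyphenyl)methanol; 2 1,2-dimethoxybenzene
Product: 3 bis(3,4-dimethoxyphenyl)methane
Conditions: 2 (8 equiv), TsOH·H2O (5 mol%), 1,2-dichloroethane, 60 °C, slow addition of 1
Reagents that add atoms: none
Why: Friedel–Crafts benzylation: acid ionises the electron-rich benzylic alcohol to the 3,4-dimethoxybenzyl cation, which the large excess of veratrole should capture at C4 (para to a methoxy group), the excess and slow addition suppressing self-condensation of 1 and over-benzylation of 3.

Step 2
Reactants: 3 bis(3,4-dimethoxyphenyl)methane; 4 (2S,3S)-2,3-dimethyloxirane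
Product: 6 (2S,3S)-4,4-bis(3,4-dimethoxyphenyl)-3-methylbutan-2-ol, via diarylmethyllithium 5 (not isolated)
Conditions: n-BuLi (1.0 equiv), THF, −20 → 0 °C; then 4 (1.5 equiv), 0 °C → rt, sealed; then H2O
Reagents that add atoms: none
Why: Epoxide ring opening by a stabilised organolithium: the doubly benzylic C–H of 3 is the thermodynamically most acidic site, the two carbons of the C2-symmetric trans-epoxide are equivalent so no regiochemical question arises, and SN2 attack with inversion at the attacked carbon sets the stereocentre that becomes C2 of the target as S (the carbinol centre is removed in step 3).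

Step 3
Reactants: 6 (2S,3S)-4,4-bis(3,4-dimethoxyphenyl)-3-methylbutan-2-ol
Product: 7 (3S)-4,4-bis(3,4-dimethoxyphenyl)-3-methylbutan-2-one
Conditions: Dess–Martin periodinane (1.2 equiv), CH2Cl2, 0 °C → rt
Reagents that add atoms: none
Why: Dess–Martin oxidation of a secondary alcohol under near-neutral conditions should deliver the methyl ketone without enolisation, so the adjacent stereocentre set in step 2 is kept.

Step 4
Reactants: 7 (3S)-4,4-bis(3,4-dimethoxyphenyl)-3-methylbutan-2-one
Product: 8 (3S)-4,4-bis(3,4-dimethoxyphenyl)-1-methoxy-2,3-dimethylbut-1-ene (E/Z mixture)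
Conditions: Ph3P(CH2OMe)Cl (2.0 equiv), KOt-Bu (1.9 equiv), THF, 0 °C; then 7, 0 °C → rt
Reagents that add atoms: (methoxymethyl)triphenylphosphonium chloride, COC[P+](c1ccccc1)(c1ccccc1)c1ccccc1.[Cl-]
Why: Wittig methoxymethylenation converts the carbonyl carbon into C3 (still carrying its methyl group) and brings in C4 at the aldehyde oxidation level as an enol ether; addition of the ylide to the carbonyl should outpace deprotonation of the hindered C–H flanked by the diarylmethyl group, and the E/Z geometry is irrelevant because C3 is reprotonated and then becomes sp2 in step 5.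

Step 5
Reactants: 8 (3S)-4,4-bis(3,4-dimethoxyphenyl)-1-methoxy-2,3-dimethylbut-1-ene (E/Z mixture)
Product: 11 (1R,2S)-1-(3,4-dimethoxyphenyl)-6,7-dimethoxy-2,3-dimethyl-1,2-dihydronaphthalene, via methoxycarbenium ion 9 (not isolated), via 4-methoxytetralin 10 (not isolated)
Conditions: camphor-10-sulfonic acid (10 mol%), CH2Cl2 (0.02 M), 0 → 40 °C
Reagents that add atoms: none
Why: Protonation of the enol ether at C3 gives the methoxycarbenium ion 9, whose electrophilic carbon (the future C4) is attacked by one veratryl ring at its position para to a methoxy group (the future C4a); the benzylic methyl ether 10, activated by the para C7 methoxy group, then ionises and loses the C3 proton (E1) to give the conjugated C3=C4 bond and methanol. The closest known reaction type is the acid-catalysed Friedel–Crafts cyclodehydration of 4,4-diarylbutanals and their acetals or enol ethers to 1-aryl-1,2-dihydronaphthalenes, as used for aryl-dihydronaphthalene lignans. Ring B closes in a 6-exo-trig sense with respect to the C=O+ bond, through a chair-like six-membered transition state in which the arene is the π-nucleophile. C1 becomes stereogenic only here: its two veratryl groups are diastereotopic, and the existing C2 stereocentre (S) selects between them, because closure that leaves the spectator aryl trans to the C2 methyl avoids the gauche aryl/methyl interaction of the cis transition state and leads to the more stable trans half-chair, so C1 should emerge R. The step needs this diastereotopic-group selectivity (secured by 1,2-induction from C2) and attack para rather than ortho to methoxy (secured by the less hindered, more activated ring position); the C3 configuration of 9 and 10 is inconsequential because C3 ends sp2, and high dilution with only catalytic acid should keep the electron-rich styrene from oligomerising.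

**Compound list**

1 | (3,4-dimethoxyphenyl)methanol (veratryl alcohol) | COc1ccc(CO)cc1OC | starting material
2 | 1,2-dimethoxybenzene (veratrole) | COc1ccccc1OC | starting material
3 | bis(3,4-dimethoxyphenyl)methane | COc1ccc(Cc2ccc(OC)c(OC)c2)cc1OC | intermediate
4 | (2S,3S)-2,3-dimethyloxirane | C[C@@H]1O[C@H]1C | starting material
5 | [bis(3,4-dimethoxyphenyl)methyl]lithium (not isolated) | COc1ccc(C([Li])c2ccc(OC)c(OC)c2)cc1OC | intermediate
6 | (2S,3S)-4,4-bis(3,4-dimethoxyphenyl)-3-methylbutan-2-ol | C[C@H]([C@@H](O)C)C(c1ccc(OC)c(OC)c1)c1ccc(OC)c(OC)c1 | intermediate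
7 | (3S)-4,4-bis(3,4-dimethoxyphenyl)-3-methylbutan-2-one | C[C@H](C(C)=O)C(c1ccc(OC)c(OC)c1)c1ccc(OC)c(OC)c1 | intermediate
8 | (3S)-4,4-bis(3,4-dimethoxyphenyl)-1-methoxy-2,3-dimethylbut-1-ene (E/Z mixture) | COC=C(C)[C@@H](C)C(c1ccc(OC)c(OC)c1)c1ccc(OC)c(OC)c1 | intermediate
9 | methoxycarbenium ion from C3-protonation of 8, (3S), C2 epimers (not isolated) | C[O+]=CC(C)[C@@H](C)C(c1ccc(OC)c(OC)c1)c1ccc(OC)c(OC)c1 | intermediate
10 | (1R,2S)-1-(3,4-dimethoxyphenyl)-4,6,7-trimethoxy-2,3-dimethyl-1,2,3,4-tetrahydronaphthalene, C3/C4 epimers (not isolated) | COc1ccc([C@@H]2c3cc(OC)c(OC)cc3C(OC)C(C)[C@H]2C)cc1OC | intermediate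
11 | (1R,2S)-1-(3,4-dimethoxyphenyl)-6,7-dimethoxy-2,3-dimethyl-1,2-dihydronaphthalene (CNP0238419.1) | COc1ccc([C@@H]2c3cc(OC)c(OC)cc3C=C(C)[C@H]2C)cc1OC | target

**Step count**

Total step count: 5. Longest linear sequence: 5 steps (1 → 3 → 6 → 7 → 8 → 11).

**Steps most likely to fail**

(a) Step 5, the key cyclisation. What may go wrong is incomplete discrimination between the two diastereotopic veratryl rings (erosion of the configuration at C1), together with acid-induced oligomerisation of the electron-rich styrene while it accumulates in the acidic medium. The fallback sets out from 8 and returns at 11, closing the same C4–C4a bond as a Friedel–Crafts acylation one oxidation level higher. Compound 8 would be hydrolysed and oxidised in one operation with Jones reagent (CrO3, H2SO4, acetone, 0 °C) to (3S)-4,4-bis(3,4-dimethoxyphenyl)-2,3-dimethylbutanoic acid F1. Ring closure with trifluoroacetic anhydride (CH2Cl2, 0 °C) should then give the tetralone (3S,4R)-4-(3,4-dimethoxyphenyl)-6,7-dimethoxy-2,3-dimethyl-3,4-dihydronaphthalen-1(2H)-one F2, a stable ketone at which any C4 epimer could be removed by crystallisation or chromatography. NaBH4 (MeOH, 0 °C) would give (3S,4R)-4-(3,4-dimethoxyphenyl)-6,7-dimethoxy-2,3-dimethyl-1,2,3,4-tetrahydronaphthalen-1-ol F3, and brief treatment with catalytic TsOH (toluene, rt) should dehydrate it to 11, so the sensitive alkene appears only in the last, mild operation.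

(b) Step 2, the epoxide opening. What may go wrong is slow SN2 attack of the bulky, charge-delocalised carbanion on a secondary epoxide carbon, which would let ortho-lithiation of the veratryl rings or base-induced isomerisation of the epoxide to an allylic alkoxide compete. The fallback sets out from 3 and returns at 7, reversing the polarity of the benzhydrylic carbon. DDQ in CH2Cl2–MeOH would oxidise 3 to bis(3,4-dimethoxyphenyl)methyl methyl ether F4. F4 would be ionised with TESOTf/2,6-lutidine and captured by the chelated nickel enolate (catalytic (Me3P)2NiCl2, CH2Cl2, −20 °C) of (R)-4-isopropyl-3-propanoyl-1,3-thiazolidine-2-thione. This SN1-type alkylation anti to the isopropyl group should give (4R)-3-[(2S)-3,3-bis(3,4-dimethoxyphenyl)-2-methylpropanoyl]-4-(propan-2-yl)-1,3-thiazolidine-2-thione F5. Displacement of the auxiliary with MeNH(OMe)·HCl/imidazole would give (2S)-3,3-bis(3,4-dimethoxyphenyl)-N-methoxy-N,2-dimethylpropanamide F6, and MeMgBr (THF, 0 °C) should deliver 7.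

(c) Step 4, the Wittig reaction. What may go wrong is enolisation of the hindered ketone by the basic ylide, leading to epimerisation of the stereocentre next to the carbonyl or to incomplete olefination. The fallback sets out from 7 and returns at 11, introducing C4 without a basic reagent. Methylenation with Cp2TiMe2 (toluene, 65 °C) would give (3S)-4,4-bis(3,4-dimethoxyphenyl)-2,3-dimethylbut-1-ene F7. Hydroboration with 9-BBN and NaOH/H2O2 work-up should give (3S)-4,4-bis(3,4-dimethoxyphenyl)-2,3-dimethylbutan-1-ol F8 (C2 epimers, inconsequential). Dess–Martin oxidation would give (3S)-4,4-bis(3,4-dimethoxyphenyl)-2,3-dimethylbutanal F9, which under the acid conditions of step 5 should undergo the same ring-selective cyclodehydration, with loss of water, to 11.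

**Further compounds**

F1 | step 5 | (3S)-4,4-bis(3,4-dimethoxyphenyl)-2,3-dimethylbutanoic acid (C2 epimers) | OC(=O)C(C)[C@@H](C)C(c1ccc(OC)c(OC)c1)c1ccc(OC)c(OC)c1
F2 | step 5 | (3S,4R)-4-(3,4-dimethoxyphenyl)-6,7-dimethoxy-2,3-dimethyl-3,4-dihydronaphthalen-1(2H)-one (C2 epimers) | COc1ccc([C@@H]2c3cc(OC)c(OC)cc3C(=O)C(C)[C@H]2C)cc1OC
F3 | step 5 | (3S,4R)-4-(3,4-dimethoxyphenyl)-6,7-dimethoxy-2,3-dimethyl-1,2,3,4-tetrahydronaphthalen-1-ol (C1/C2 epimers) | COc1ccc([C@@H]2c3cc(OC)c(OC)cc3C(O)C(C)[C@H]2C)cc1OC
F4 | step 2 | bis(3,4-dimethoxyphenyl)methyl methyl ether | COC(c1ccc(OC)c(OC)c1)c1ccc(OC)c(OC)c1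
F5 | step 2 | (4R)-3-[(2S)-3,3-bis(3,4-dimethoxyphenyl)-2-methylpropanoyl]-4-(propan-2-yl)-1,3-thiazolidine-2-thione | C[C@H](C(=O)N1C(=S)SC[C@H]1C(C)C)C(c1ccc(OC)c(OC)c1)c1ccc(OC)c(OC)c1
F6 | step 2 | (2S)-3,3-bis(3,4-dimethoxyphenyl)-N-methoxy-N,2-dimethylpropanamide | C[C@H](C(=O)N(C)OC)C(c1ccc(OC)c(OC)c1)c1ccc(OC)c(OC)c1
F7 | step 4 | (3S)-4,4-bis(3,4-dimethoxyphenyl)-2,3-dimethylbut-1-ene | C=C(C)[C@@H](C)C(c1ccc(OC)c(OC)c1)c1ccc(OC)c(OC)c1
F8 | step 4 | (3S)-4,4-bis(3,4-dimethoxyphenyl)-2,3-dimethylbutan-1-ol (C2 epimers) | OCC(C)[C@@H](C)C(c1ccc(OC)c(OC)c1)c1ccc(OC)c(OC)c1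
F9 | step 4 | (3S)-4,4-bis(3,4-dimethoxyphenyl)-2,3-dimethylbutanal (C2 epimers) | O=CC(C)[C@@H](C)C(c1ccc(OC)c(OC)c1)c1ccc(OC)c(OC)c1
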